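**Assumption:** the target SMILES decodes to (2R,3S), 2,3‑trans, i.e. the (+)-catechin series with an (E)-geranyl group at C5′ (ortho to 4′‑OH); (+)-catechin is taken as a cheap commercial chiral starting material.

## Retrosynthetic overview

1. Target = (+)-catechin carrying an (E)-geranyl group on B‑ring C5′.
2. Rings A, B and C and both stereocentres are bought intact in (+)-catechin; no ring is built, so there is no ring‑formation order. Only the C5′–C1″ bond is made.
3. Key disconnection: C5′–C1″ ⇒ 4′‑O‑geranyl ether, closed by a montmorillonite‑promoted [1,3]-sigmatropic O→C geranyl shift. A thermal [3,3] shift would give the reverse, linalyl‑type isomer.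
4. All other oxygens are acetylated for that step, so the phenol released at O4′ has C5′ as its only open ortho/para position.
5. The 4′‑ether comes from Mitsunobu mono‑geranylation of the free catechol of 3,5,7‑tri‑O‑acetylcatechin, itself made from catechin by catechol ketalisation, acetylation and hydrogenolysis.

## Route

**Step 1**
Reactants: **1** (+)-catechin; **2** dichlorodiphenylmethane
Product: **3** 3′,4′‑O‑diphenylmethylene‑(+)-catechin [(2R,3S)-2-(2,2-diphenyl-1,3-benzodioxol-5-yl)chromane-3,5,7-triol]
Conditions: Ph2CCl2 (1.5 eq), K2CO3, MeCN, Ar, rt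
Reagents that add atoms: dichlorodiphenylmethane, ClC(Cl)(c1ccccc1)c1ccccc1
Why: Cyclic ketalisation by double O‑alkylation; only the vicinal 3′,4′‑diol can close the 1,3‑benzodioxole (isolated phenols give α‑chloro ethers that hydrolyse on work‑up), and C2/C3 are untouched.

**Step 2**
Reactants: **3**; **4** acetic anhydride
Product: **5** 3,5,7‑tri‑O‑acetyl‑3′,4′‑O‑diphenylmethylene‑(+)-catechin
Conditions: Ac2O, pyridine, cat. DMAP, rt
Reagents that add atoms: acetic anhydride, CC(=O)OC(C)=O
Why: Exhaustive O‑acetylation (nucleophilic acyl substitution) of the two A‑ring phenols and the 3‑OH; the ketal is stable to these conditions and the C3–O bond is not broken, so configuration is retained.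

**Step 3**
Reactants: **5**
Product: **6** 3,5,7‑tri‑O‑acetyl‑(+)-catechin (free 3′,4′‑catechol)
Conditions: H2 (1 atm), Pd(OH)2/C, THF–EtOAc, rt
Reagents that add atoms: none
Why: Hydrogenolysis of the doubly benzylic diphenylmethylene ketal (lost as Ph2CH2) frees the catechol; acetates and the chromane C2–O bond survive in this neutral, non‑alcoholic medium.

**Step 4**
Reactants: **6**; **7** geraniol
Product: **8** 3,5,7‑tri‑O‑acetyl‑4′‑O‑[(2E)-geranyl]‑(+)-catechin (3′‑OH free)
Conditions: geraniol (1.0 eq), PPh3, DIAD, THF, 0 °C → rt; silica chromatography to remove the 3′‑O‑geranyl regioisomer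
Reagents that add atoms: geraniol, CC(C)=CCC/C(C)=C/CO
Why: Mitsunobu etherification under base‑free conditions (no acetyl scrambling); phenoxide SN2 on the primary geranyloxyphosphonium keeps the 2E geometry, the masked 3‑OH cannot be inverted, and because the two catechol OH groups are electronically similar an approximately 1:1 mixture of 4′‑/3′‑ethers is expected, from which **8** is isolated (assigned by NOE OCH2↔H‑5′).

**Step 5**
Reactants: **8**; **4** acetic anhydride
Product: **9** 3,3′,5,7‑tetra‑O‑acetyl‑4′‑O‑geranyl‑(+)-catechin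
Conditions: Ac2O, pyridine, cat. DMAP, CH2Cl2, rt
Reagents that add atoms: acetic anhydride, CC(=O)OC(C)=O
Why: Acetylation of the remaining 3′‑phenol blocks O→O geranyl transfer in the next step and leaves C5′ as the only nucleophilic site next to O4′.

**Step 6 (key step)**
Reactants: **9**
Product: **10** 3,3′,5,7‑tetra‑O‑acetyl derivative of the target (4′‑OH free)
Conditions: montmorillonite K10 (oven‑dried), CH2Cl2, 0 °C → rt, 1–3 h, filter as soon as **9** is consumed
Reagents that add atoms: none
Why: Clay‑promoted [1,3]-sigmatropic O→C shift (Claisen‑type, via a surface‑bound tight aryloxide/geranyl ion pair) that delivers the primary allyl terminus with retained 2E geometry to C5′, the only unsubstituted position ortho/para to the departing O4′ (C3′ bears OAc, C1′ is substituted); the acetylated A ring is too deactivated to intercept the allyl fragment and C2/C3 are not involved.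

**Step 7**
Reactants: **10**
Product: **11** target, (2R,3S)-2-{3-[(2E)-3,7-dimethylocta-2,6-dien-1-yl]-4,5-dihydroxyphenyl}chromane-3,5,7-triol
Conditions: K2CO3, degassed MeOH, Ar, 0 °C → rt; neutralise with Amberlite IR‑120 (H+)
Reagents that add atoms: none
Why: Zemplén‑type methanolysis removes the three aryl acetates and the 3‑O‑acetate; cold, oxygen‑free, weakly basic conditions avoid catechol autoxidation and base‑induced C2 epimerisation, and the 1,5‑diene is inert.

## Compound list

1 | (+)-catechin, (2R,3S)-2-(3,4-dihydroxyphenyl)chromane-3,5,7-triol | Oc1ccc([C@H]2Oc3cc(O)cc(O)c3C[C@@H]2O)cc1O | starting material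
2 | dichlorodiphenylmethane | ClC(Cl)(c1ccccc1)c1ccccc1 | starting material
3 | 3′,4′‑O‑diphenylmethylene‑(+)-catechin | c1ccccc1C1(c2ccccc2)Oc2ccc([C@H]3Oc4cc(O)cc(O)c4C[C@@H]3O)cc2O1 | intermediate
4 | acetic anhydride | CC(=O)OC(C)=O | starting material
5 | 3,5,7‑tri‑O‑acetyl‑3′,4′‑O‑diphenylmethylene‑(+)-catechin | c1ccccc1C1(c2ccccc2)Oc2ccc([C@H]3Oc4cc(OC(C)=O)cc(OC(C)=O)c4C[C@@H]3OC(C)=O)cc2O1 | intermediate
6 | 3,5,7‑tri‑O‑acetyl‑(+)-catechin | Oc1ccc([C@H]2Oc3cc(OC(C)=O)cc(OC(C)=O)c3C[C@@H]2OC(C)=O)cc1O | intermediate
7 | geraniol, (2E)-3,7-dimethylocta-2,6-dien-1-ol | CC(C)=CCC/C(C)=C/CO | starting material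
8 | 3,5,7‑tri‑O‑acetyl‑4′‑O‑geranyl‑(+)-catechin | CC(C)=CCC/C(C)=C/COc1ccc([C@H]2Oc3cc(OC(C)=O)cc(OC(C)=O)c3C[C@@H]2OC(C)=O)cc1O | intermediate
9 | 3,3′,5,7‑tetra‑O‑acetyl‑4′‑O‑geranyl‑(+)-catechin | CC(C)=CCC/C(C)=C/COc1ccc([C@H]2Oc3cc(OC(C)=O)cc(OC(C)=O)c3C[C@@H]2OC(C)=O)cc1OC(C)=O | intermediate
10 | 3,3′,5,7‑tetra‑O‑acetyl derivative of the target | CC(C)=CCC/C(C)=C/Cc1cc([C@H]2Oc3cc(OC(C)=O)cc(OC(C)=O)c3C[C@@H]2OC(C)=O)cc(OC(C)=O)c1O | intermediate
11 | CID44420736 | CC(C)=CCC/C(C)=C/Cc1cc([C@H]2Oc3cc(O)cc(O)c3C[C@@H]2O)cc(O)c1O | target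

## Summary

Total steps: 7. Longest linear sequence: 7 (fully linear from **1**).

Steps most likely to fail, each with a fallback:

1. **Step 6 (K10 [1,3] shift).** Risks are de‑geranylation, acid cyclisation of the product to a chromane, and cyclisation of the geranyl fragment; a moderate yield is expected. Fallback: switch to a true thermal [3,3] aromatic Claisen. Etherify O4′ with the tertiary propargylic unit (3,7‑dimethyloct‑6‑en‑1‑yn‑3‑yl carbonate, Cu‑catalysed), Lindlar‑reduce to the linalyl‑type aryl ether, and heat. The allyl inversion then gives the linear chain at C5′, at the cost of an E/Z mixture that needs AgNO3–silica separation.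

2. **Step 4 (mono‑geranylation of the catechol).** The 3′/4′ selectivity is statistical, and catechols can sequester PPh3/DIAD as a cyclic dioxyphosphorane. Fallback: change the protecting‑group logic to silyl ethers (3,5,7‑tris‑TBS instead of acetates) so a Williamson alkylation with geranyl bromide/K2CO3 can be used. The unwanted 3′‑ether would be returned to the catechol by Pd(0)‑catalysed de‑geranylation and recycled.

3. **Step 1 (catechol‑selective ketalisation of unprotected catechin).** The yield is typically only moderate and the substrate is oxidation‑prone under base. Fallback: drop the ketal/hydrogenolysis pair and mask the catechol transiently as its phenylboronate (PhB(OH)2), acetylate the 3,5,7‑OH groups in the same pot, and release the catechol with pinacol or aqueous work‑up to reach **6** directly.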